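The route rests on disconnecting the O2–C6 bond of the 1,2-dioxane ring. The feature exploited is the quaternary peroxy carbon C6, whose methyl and CH2R groups are sterically alike: its configuration is pre-encoded as the E geometry of an acyclic C5=C6 alkene next to the C4 methyl stereocentre. In one operation an iodonium-triggered 6-endo closure of a C3 hydroperoxide onto that alkene forms the ring and the O2–C6 and C5–I bonds and sets C6 (and C5). The precursor is an open-chain (3S,4R)-anti hydroperoxide carrying the E-trisubstituted C5=C6 alkene, an electron-poor methyl enoate arm (C7–C10) and a silyl-protected C1 alcohol; the phenyl diene and the C1 ester follow afterwards.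

Key step: step 9

Remarks:
- Atom labels C1–C12 follow the target chain: C1 is the ester carbon, C3 carries O1, C6 carries O2, C12 is the benzylic CH2. TBS = tert-butyldimethylsilyl.
- The enoate arm is carried as a methyl ester, so that methoxide exchange during the methanolic perhydrolysis of step 8 is degenerate. The C3 hydroxyl is carried unprotected.
- (S)-TRIP = (S)-3,3′-bis(2,4,6-triisopropylphenyl)-1,1′-binaphthalene-2,2′-diyl hydrogen phosphate.
- Only discrete covalent intermediates of telescoped steps are numbered. Metal alkoxides hydrolysed on work-up and transient ions or radicals are not.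

Step 1
Reactants: 1 3-(TBSO)propanal; 2 (Z)-crotylboronic acid pinacol ester
Product: 4 (3R,4R)-1-(TBSO)-4-methylhex-5-en-3-ol, via boronate ester 3 (not isolated)
Conditions: (S)-TRIP (5 mol %), 4 Å molecular sieves, toluene, −30 °C; then aq. NaHCO3
Reagents that add atoms: none
Why: Chiral phosphoric acid-catalysed crotylboration through a closed chair (Zimmerman–Traxler) transition state, in which the Z-boronate makes C3-OH and C4-Me syn and the (S)-acid is expected, by analogy with the established sense of induction of this catalyst class, to direct attack to the aldehyde Si face (3R).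

Step 2
Reactants: 4 (3R,4R)-1-(TBSO)-4-methylhex-5-en-3-ol; 5 ethyl 2-(triphenylphosphoranylidene)propanoate
Product: 8 ethyl (2E,4R,5R)-7-(TBSO)-5-hydroxy-2,4-dimethylhept-2-enoate, via ozonide 6 (not isolated), via hydroxy aldehyde 7 (not isolated)
Conditions: O3, CH2Cl2, −78 °C; PPh3, −78 °C → rt; water wash, concentrate; crude 7, 5 (1.5 equiv), CH2Cl2, rt
Reagents that add atoms: none
Why: Ozonolysis with reductive work-up followed by a Wittig olefination with a stabilised ylide, which needs no base (the epimerisable C4 of the β-hydroxy aldehyde is not enolised) and should give the E-trisubstituted enoate, placing the future C7 trans to C4.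

Step 3
Reactants: 8 ethyl (2E,4R,5R)-7-(TBSO)-5-hydroxy-2,4-dimethylhept-2-enoate
Product: 9 (2E,4R,5R)-7-(TBSO)-2,4-dimethylhept-2-ene-1,5-diol
Conditions: i-Bu2AlH (3.5 equiv), CH2Cl2, −78 °C; aq. potassium sodium tartrate
Reagents that add atoms: none
Why: 1,2-Reduction of an α,β-unsaturated ester to the allylic alcohol by i-Bu2AlH, which touches neither the stereocentres nor the alkene geometry.

Step 4
Reactants: 9 (2E,4R,5R)-7-(TBSO)-2,4-dimethylhept-2-ene-1,5-diol
Product: 10 (3R,4R,5E)-7-bromo-1-(TBSO)-4,6-dimethylhept-5-en-3-ol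
Conditions: NBS, Me2S, CH2Cl2, −20 → 0 °C
Reagents that add atoms: N-bromosuccinimide, O=C1CCC(=O)N1Br
Why: Corey–Kim-type halogenation, in which only the allylic alkoxysulfonium ion is displaced by bromide while the secondary one, with no base added, reverts to the C3 alcohol on work-up; the E alkene keeps C3-OH out of reach of C7, so no cyclic ether can form.

Step 5
Reactants: 11 methyl but-2-ynoate
Product: 13 methyl (2E)-3-(tributylstannyl)but-2-enoate, via alkenylcopper 12 (not isolated)
Conditions: Bu3SnH, LiN(i-Pr)2, THF, −30 °C; CuBr·SMe2, −78 °C; then 11, MeOH, −78 °C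
Reagents that add atoms: tributyltin hydride, CCCC[SnH](CCCC)CCCC
Why: Stannylcupration (conjugate syn addition of a stannylcopper reagent to an ynoate), where protonation of the kinetic adduct at −78 °C keeps tin and hydrogen cis, that is tin trans to the ester (E).

Step 6
Reactants: 10 (3R,4R,5E)-7-bromo-1-(TBSO)-4,6-dimethylhept-5-en-3-ol; 13 methyl (2E)-3-(tributylstannyl)but-2-enoate
Product: 14 methyl (2E,5E,7R,8R)-10-(TBSO)-8-hydroxy-3,5,7-trimethyldeca-2,5-dienoate
Conditions: Pd2(dba)3 (2.5 mol %), P(2-furyl)3 (10 mol %), NMP, 40 °C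
Reagents that add atoms: none
Why: Stille coupling of an allylic bromide with an alkenylstannane, in which zerovalent palladium forms a π-allyl complex that couples at its unhindered CH2 terminus (C7) with retention of both alkene geometries under neutral conditions that spare the free hydroxyl and the doubly allylic C7 methylene.

Step 7
Reactants: 14 methyl (2E,5E,7R,8R)-10-(TBSO)-8-hydroxy-3,5,7-trimethyldeca-2,5-dienoate
Product: 15 methyl (2E,5E,7R,8R)-10-(TBSO)-8-(methanesulfonyloxy)-3,5,7-trimethyldeca-2,5-dienoate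
Conditions: MsCl, Et3N, CH2Cl2, 0 °C; used at once
Reagents that add atoms: methanesulfonyl chloride, CS(=O)(=O)Cl
Why: O-Sulfonylation of the secondary alcohol (via sulfene) with retention at C3, giving the leaving group for the inversion.

Step 8
Reactants: 15 methyl (2E,5E,7R,8R)-10-(TBSO)-8-(methanesulfonyloxy)-3,5,7-trimethyldeca-2,5-dienoate
Product: 16 methyl (2E,5E,7R,8S)-10-(TBSO)-8-hydroperoxy-3,5,7-trimethyldeca-2,5-dienoate
Conditions: 50% aq. H2O2 (large excess), KOH, MeOH, 0 °C → rt
Reagents that add atoms: hydrogen peroxide, OO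
Why: Alkaline perhydrolysis of a secondary sulfonate, an SN2 displacement by the α-effect nucleophile HOO− that inverts C3 and so turns the syn alcohol series into the anti (3S,4R) hydroperoxide, while the excess H2O2 keeps free hydroxide low and the hindered conjugated methyl ester can only exchange degenerately with methanol.

Step 9
Reactants: 16 methyl (2E,5E,7R,8S)-10-(TBSO)-8-hydroperoxy-3,5,7-trimethyldeca-2,5-dienoate
Product: 17 methyl (2E)-4-[(3S,4R,5S,6S)-6-[2-(TBSO)ethyl]-4-iodo-3,5-dimethyl-1,2-dioxan-3-yl]-3-methylbut-2-enoate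
Conditions: NIS (1.3 equiv), CH2Cl2, 0 °C, dark
Reagents that add atoms: N-iodosuccinimide, O=C1CCC(=O)N1I
Why: NIS converts the electron-rich C5=C6 alkene reversibly into an iodonium ion, which the terminal hydroperoxide oxygen opens anti to iodine at the tertiary carbon C6, creating the O2–C6 and C5–I bonds. The closest known reaction type is the halonium-induced cyclisation of unsaturated hydroperoxides (cycloperoxyiodination), with peroxymercuration as its mercury counterpart. The 1,2-dioxane closes in the 6-endo-trig mode, since Markovnikov opening at tertiary C6 outweighs the 5-exo alternative at secondary C5. C6 is controlled by the E alkene geometry (the C7 chain, trans to C4 on the alkene, becomes equatorial and the cis methyl axial) together with the face attacked, and C5 by the anti addition, which leaves iodine equatorial. The step needs Markovnikov 6-endo attack on a single alkene face, and the face is secured by the chair transition state with the C3 arm and the C4 methyl both equatorial, the opposite face demanding both axial plus a 1,3-diaxial methyl–methyl clash between C4 and C6. The enoate alkene is too electron-poor to take up iodine and the silyl ether oxygen has no favourable ring size to C5 or C6, so neither competes.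

Step 10
Reactants: 17 methyl (2E)-4-[(3S,4R,5S,6S)-6-[2-(TBSO)ethyl]-4-iodo-3,5-dimethyl-1,2-dioxan-3-yl]-3-methylbut-2-enoate
Product: 18 methyl (2E)-4-[(3R,5R,6S)-6-[2-(TBSO)ethyl]-3,5-dimethyl-1,2-dioxan-3-yl]-3-methylbut-2-enoate
Conditions: Bu3SnH (3 equiv, 0.3 M), Et3B (0.2 equiv), air, toluene, 0 °C
Reagents that add atoms: none
Why: Radical chain dehalogenation, in which the ring C5 radical is trapped by the concentrated stannane before it can attack the O–O bond, because an endocyclic peroxide cannot reach the collinear geometry that epoxide formation requires.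

Step 11
Reactants: 18 methyl (2E)-4-[(3R,5R,6S)-6-[2-(TBSO)ethyl]-3,5-dimethyl-1,2-dioxan-3-yl]-3-methylbut-2-enoate
Product: 19 (2E)-4-[(3R,5R,6S)-6-[2-(TBSO)ethyl]-3,5-dimethyl-1,2-dioxan-3-yl]-3-methylbut-2-en-1-ol
Conditions: i-Bu2AlH (2.5 equiv), CH2Cl2, −78 °C; aq. potassium sodium tartrate
Reagents that add atoms: none
Why: 1,2-Reduction of the enoate to the allylic alcohol by i-Bu2AlH at −78 °C, conditions under which a dialkyl peroxide is inert.

Step 12
Reactants: 19 (2E)-4-[(3R,5R,6S)-6-[2-(TBSO)ethyl]-3,5-dimethyl-1,2-dioxan-3-yl]-3-methylbut-2-en-1-ol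
Product: 20 (2E)-4-[(3R,5R,6S)-6-[2-(TBSO)ethyl]-3,5-dimethyl-1,2-dioxan-3-yl]-3-methylbut-2-enal
Conditions: activated MnO2, CH2Cl2, rt
Reagents that add atoms: none
Why: Chemoselective allylic alcohol oxidation on MnO2, which should give the E enal without affecting the peroxide or the silyl ether.

Step 13
Reactants: 21 1-phenyl-1H-tetrazole-5-thiol; 22 (2-bromoethyl)benzene
Product: 23 1-phenyl-5-[(2-phenylethyl)sulfanyl]-1H-tetrazole
Conditions: K2CO3, acetone, rt
Reagents that add atoms: none
Why: SN2 S-alkylation of the tetrazole thiolate by a primary bromide.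

Step 14
Reactants: 23 1-phenyl-5-[(2-phenylethyl)sulfanyl]-1H-tetrazole
Product: 24 1-phenyl-5-[(2-phenylethyl)sulfonyl]-1H-tetrazole
Conditions: 30% aq. H2O2, (NH4)6Mo7O24·4H2O (10 mol %), EtOH, 0 °C → rt
Reagents that add atoms: hydrogen peroxide, OO
Why: Molybdate-catalysed oxidation of the sulfide to the sulfone, the standard preparation of Julia–Kocienski reagents.

Step 15
Reactants: 20 (2E)-4-[(3R,5R,6S)-6-[2-(TBSO)ethyl]-3,5-dimethyl-1,2-dioxan-3-yl]-3-methylbut-2-enal; 24 1-phenyl-5-[(2-phenylethyl)sulfonyl]-1H-tetrazole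
Product: 25 tert-butyl{2-[(3S,4R,6R)-4,6-dimethyl-6-[(2E,4E)-2-methyl-6-phenylhexa-2,4-dien-1-yl]-1,2-dioxan-3-yl]ethoxy}dimethylsilane
Conditions: 24 (1.3 equiv), KN(SiMe3)2, DME, −60 °C, 20 min; then 20, −60 °C → rt; aq. NH4Cl
Reagents that add atoms: none
Why: Julia–Kocienski olefination (addition of the metalated phenyltetrazolyl sulfone to the enal, Smiles rearrangement, loss of SO2 and tetrazolone), which with potassium in DME should give the E C10=C11 alkene, and which is run while C1 is still a silyl ether so that no carbonyl acidifies the hydrogens next to the peroxide.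

Step 16
Reactants: 25 tert-butyl{2-[(3S,4R,6R)-4,6-dimethyl-6-[(2E,4E)-2-methyl-6-phenylhexa-2,4-dien-1-yl]-1,2-dioxan-3-yl]ethoxy}dimethylsilane
Product: 26 2-[(3S,4R,6R)-4,6-dimethyl-6-[(2E,4E)-2-methyl-6-phenylhexa-2,4-dien-1-yl]-1,2-dioxan-3-yl]ethan-1-ol
Conditions: HF·pyridine, pyridine, THF, 0 °C → rt
Reagents that add atoms: none
Why: Fluoride cleavage of a primary silyl ether under buffered, non-basic conditions that should leave the dioxane and the diene intact.

Step 17
Reactants: 26 2-[(3S,4R,6R)-4,6-dimethyl-6-[(2E,4E)-2-methyl-6-phenylhexa-2,4-dien-1-yl]-1,2-dioxan-3-yl]ethan-1-ol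
Product: 28 [(3S,4R,6R)-4,6-dimethyl-6-[(2E,4E)-2-methyl-6-phenylhexa-2,4-dien-1-yl]-1,2-dioxan-3-yl]acetic acid, via aldehyde 27 (not isolated)
Conditions: TEMPO (20 mol %), PhI(OAc)2 (2.5 equiv), MeCN/H2O 1:1, rt
Reagents that add atoms: water, O
Why: Oxoammonium-mediated (TEMPO/PhI(OAc)2) oxidation of the primary alcohol through the aldehyde hydrate to the acid in a slightly acidic medium, which avoids base-induced β-elimination of the peroxide from the β-peroxy aldehyde.

Step 18
Reactants: 28 [(3S,4R,6R)-4,6-dimethyl-6-[(2E,4E)-2-methyl-6-phenylhexa-2,4-dien-1-yl]-1,2-dioxan-3-yl]acetic acid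
Product: 29 methyl [(3S,4R,6R)-4,6-dimethyl-6-[(2E,4E)-2-methyl-6-phenylhexa-2,4-dien-1-yl]-1,2-dioxan-3-yl]acetate
Conditions: Me3SiCHN2, MeOH/toluene 1:4, 0 °C
Reagents that add atoms: trimethylsilyldiazomethane, C[Si](C)(C)C=[N+]=[N-]
Why: Neutral O-methylation of the carboxylic acid by a diazoalkane, avoiding the base that would open the β-peroxy ester by a retro-oxa-Michael reaction.

Compound list
1 | 3-(TBSO)propanal | CC(C)(C)[Si](C)(C)OCCC=O | starting material
2 | (Z)-crotylboronic acid pinacol ester | C/C=C\CB1OC(C)(C)C(C)(C)O1 | starting material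
3 | 2-{[(3R,4R)-1-(TBSO)-4-methylhex-5-en-3-yl]oxy}-4,4,5,5-tetramethyl-1,3,2-dioxaborolane | CC(C)(C)[Si](C)(C)OCC[C@@H](OB1OC(C)(C)C(C)(C)O1)[C@H](C)C=C | intermediate
4 | (3R,4R)-1-(TBSO)-4-methylhex-5-en-3-ol (3,4-syn) | CC(C)(C)[Si](C)(C)OCC[C@@H](O)[C@H](C)C=C | intermediate
5 | ethyl 2-(triphenylphosphoranylidene)propanoate | CCOC(=O)C(C)=P(c1ccccc1)(c1ccccc1)c1ccccc1 | starting material
6 | (3R,4S)-1-(TBSO)-4-(1,2,4-trioxolan-3-yl)pentan-3-ol (ozonide of 4, trioxolane carbon unassigned) | CC(C)(C)[Si](C)(C)OCC[C@@H](O)[C@H](C)C1OCOO1 | intermediate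
7 | (2S,3R)-5-(TBSO)-3-hydroxy-2-methylpentanal | CC(C)(C)[Si](C)(C)OCC[C@@H](O)[C@H](C)C=O | intermediate
8 | ethyl (2E,4R,5R)-7-(TBSO)-5-hydroxy-2,4-dimethylhept-2-enoate | CC(C)(C)[Si](C)(C)OCC[C@@H](O)[C@H](C)/C=C(\C)C(=O)OCC | intermediate
9 | (2E,4R,5R)-7-(TBSO)-2,4-dimethylhept-2-ene-1,5-diol | CC(C)(C)[Si](C)(C)OCC[C@@H](O)[C@H](C)/C=C(\C)CO | intermediate
10 | (3R,4R,5E)-7-bromo-1-(TBSO)-4,6-dimethylhept-5-en-3-ol | CC(C)(C)[Si](C)(C)OCC[C@@H](O)[C@H](C)/C=C(\C)CBr | intermediate
11 | methyl but-2-ynoate | CC#CC(=O)OC | starting material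
12 | methyl (2Z)-2-cuprio-3-(tributylstannyl)but-2-enoate (tin and copper cis) | CCCC[Sn](CCCC)(CCCC)/C(C)=C(\[Cu])C(=O)OC | intermediate
13 | methyl (2E)-3-(tributylstannyl)but-2-enoate | CCCC[Sn](CCCC)(CCCC)/C(C)=C/C(=O)OC | intermediate
14 | methyl (2E,5E,7R,8R)-10-(TBSO)-8-hydroxy-3,5,7-trimethyldeca-2,5-dienoate | CC(C)(C)[Si](C)(C)OCC[C@@H](O)[C@H](C)/C=C(\C)C/C(C)=C/C(=O)OC | intermediate
15 | methyl (2E,5E,7R,8R)-10-(TBSO)-8-(methanesulfonyloxy)-3,5,7-trimethyldeca-2,5-dienoate | CC(C)(C)[Si](C)(C)OCC[C@@H](OS(C)(=O)=O)[C@H](C)/C=C(\C)C/C(C)=C/C(=O)OC | intermediate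
16 | methyl (2E,5E,7R,8S)-10-(TBSO)-8-hydroperoxy-3,5,7-trimethyldeca-2,5-dienoate (chain C3 S, C4 R, anti) | CC(C)(C)[Si](C)(C)OCC[C@H](OO)[C@H](C)/C=C(\C)C/C(C)=C/C(=O)OC | intermediate
17 | methyl (2E)-4-[(3S,4R,5S,6S)-6-[2-(TBSO)ethyl]-4-iodo-3,5-dimethyl-1,2-dioxan-3-yl]-3-methylbut-2-enoate (chain C3 arm, C4 Me, C5 I and C7 chain equatorial, C6 Me axial) | CC(C)(C)[Si](C)(C)OCC[C@@H]1OO[C@@](C)(C/C(C)=C/C(=O)OC)[C@H](I)[C@H]1C | intermediate
18 | methyl (2E)-4-[(3R,5R,6S)-6-[2-(TBSO)ethyl]-3,5-dimethyl-1,2-dioxan-3-yl]-3-methylbut-2-enoate | CC(C)(C)[Si](C)(C)OCC[C@@H]1OO[C@@](C)(C/C(C)=C/C(=O)OC)C[C@H]1C | intermediate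
19 | (2E)-4-[(3R,5R,6S)-6-[2-(TBSO)ethyl]-3,5-dimethyl-1,2-dioxan-3-yl]-3-methylbut-2-en-1-ol | CC(C)(C)[Si](C)(C)OCC[C@@H]1OO[C@@](C)(C/C(C)=C/CO)C[C@H]1C | intermediate
20 | (2E)-4-[(3R,5R,6S)-6-[2-(TBSO)ethyl]-3,5-dimethyl-1,2-dioxan-3-yl]-3-methylbut-2-enal | CC(C)(C)[Si](C)(C)OCC[C@@H]1OO[C@@](C)(C/C(C)=C/C=O)C[C@H]1C | intermediate
21 | 1-phenyl-1H-tetrazole-5-thiol | Sc1nnnn1-c1ccccc1 | starting material
22 | (2-bromoethyl)benzene | BrCCc1ccccc1 | starting material
23 | 1-phenyl-5-[(2-phenylethyl)sulfanyl]-1H-tetrazole | c1ccc(CCSc2nnnn2-c2ccccc2)cc1 | intermediate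
24 | 1-phenyl-5-[(2-phenylethyl)sulfonyl]-1H-tetrazole | O=S(=O)(CCc1ccccc1)c1nnnn1-c1ccccc1 | intermediate
25 | tert-butyl{2-[(3S,4R,6R)-4,6-dimethyl-6-[(2E,4E)-2-methyl-6-phenylhexa-2,4-dien-1-yl]-1,2-dioxan-3-yl]ethoxy}dimethylsilane | CC(C)(C)[Si](C)(C)OCC[C@@H]1OO[C@@](C)(C/C(C)=C/C=C/Cc2ccccc2)C[C@H]1C | intermediate
26 | 2-[(3S,4R,6R)-4,6-dimethyl-6-[(2E,4E)-2-methyl-6-phenylhexa-2,4-dien-1-yl]-1,2-dioxan-3-yl]ethan-1-ol | OCC[C@@H]1OO[C@@](C)(C/C(C)=C/C=C/Cc2ccccc2)C[C@H]1C | intermediate
27 | [(3S,4R,6R)-4,6-dimethyl-6-[(2E,4E)-2-methyl-6-phenylhexa-2,4-dien-1-yl]-1,2-dioxan-3-yl]acetaldehyde | O=CC[C@@H]1OO[C@@](C)(C/C(C)=C/C=C/Cc2ccccc2)C[C@H]1C | intermediate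
28 | [(3S,4R,6R)-4,6-dimethyl-6-[(2E,4E)-2-methyl-6-phenylhexa-2,4-dien-1-yl]-1,2-dioxan-3-yl]acetic acid | OC(=O)C[C@@H]1OO[C@@](C)(C/C(C)=C/C=C/Cc2ccccc2)C[C@H]1C | intermediate
29 | methyl [(3S,4R,6R)-4,6-dimethyl-6-[(2E,4E)-2-methyl-6-phenylhexa-2,4-dien-1-yl]-1,2-dioxan-3-yl]acetate | COC(=O)C[C@@H]1OO[C@@](C)(C/C(C)=C/C=C/Cc2ccccc2)C[C@H]1C | target

Total step count: 18.
Longest linear sequence: 15 steps (steps 1–4, 6–12, 15–18). Steps 5, 13 and 14 make the two side fragments.

Steps most likely to fail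

1. Step 8 (perhydrolysis of the C3 mesylate). The SN2 displacement at the β-branched C3 is slow. E2 elimination, ionisation assisted by the homoallylic C5=C6 alkene (retention or rearrangement) and attack of peroxide anion on the ester may therefore outrun it in the protic medium. The fallback sets out from mesylate 15 and changes the nucleophile and the medium. 15 would be alkylated with the cesium salt of 2-methoxyprop-2-yl hydroperoxide (made by ozonolysis of 2,3-dimethylbut-2-ene in methanol) using CsOH·H2O in DMF at 0 °C. This SN2 reaction of a protected peroxide anion in a dipolar aprotic solvent should give, with inversion, the peroxyketal methyl (2E,5E,7R,8S)-10-(TBSO)-8-[(2-methoxypropan-2-yl)peroxy]-3,5,7-trimethyldeca-2,5-dienoate F1. Brief hydrolysis with AcOH/THF/H2O at rt would unmask the hydroperoxide, and the route is rejoined at 16.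

2. Step 9 (iodoperoxidation). Competing 5-exo closure, attack on the wrong alkene face, or iodine-induced decomposition of the hydroperoxide would erode the yield of the single diastereomer. The fallback sets out from hydroperoxide 16 and replaces the irreversible halonium closure by reversible peroxymercuration. Hg(OAc)2 in CH2Cl2, followed by aqueous KBr, should give under thermodynamic control the all-equatorial organomercurial methyl (2E)-4-[(3S,4R,5S,6S)-4-(bromomercurio)-6-[2-(TBSO)ethyl]-3,5-dimethyl-1,2-dioxan-3-yl]-3-methylbut-2-enoate F2. Reductive demercuration with Bu3SnH in toluene would then give the iodine-free dioxane directly. The route is rejoined at 18, so that 17 and step 10 are bypassed.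

3. Step 15 (Julia–Kocienski olefination). Erosion of E selectivity at C10=C11 with the conjugated aldehyde, or γ-deprotonation of the enal by the sulfone anion, would lower the yield of the E,E diene. The fallback sets out from enal 20 and builds the alkene by a boron-Wittig reaction followed by cross-coupling. Lithiated bis(pinacolato)borylmethane (from CH2(Bpin)2 and lithium 2,2,6,6-tetramethylpiperidide, THF, −78 °C) should convert 20 into the trans alkenylboronate tert-butyl{2-[(3S,4R,6R)-4,6-dimethyl-6-[(2E,4E)-2-methyl-5-(4,4,5,5-tetramethyl-1,3,2-dioxaborolan-2-yl)penta-2,4-dien-1-yl]-1,2-dioxan-3-yl]ethoxy}dimethylsilane F3. Suzuki–Miyaura coupling of F3 with benzyl bromide (PdCl2(dppf), K3PO4, THF/H2O, rt) would attach C12 and the phenyl ring with retention of geometry, and the route is rejoined at 25.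

Further compounds
F1 | step 8 | methyl (2E,5E,7R,8S)-10-(TBSO)-8-[(2-methoxypropan-2-yl)peroxy]-3,5,7-trimethyldeca-2,5-dienoate | CC(C)(C)[Si](C)(C)OCC[C@H](OOC(C)(C)OC)[C@H](C)/C=C(\C)C/C(C)=C/C(=O)OC
F2 | step 9 | methyl (2E)-4-[(3S,4R,5S,6S)-4-(bromomercurio)-6-[2-(TBSO)ethyl]-3,5-dimethyl-1,2-dioxan-3-yl]-3-methylbut-2-enoate | CC(C)(C)[Si](C)(C)OCC[C@@H]1OO[C@@](C)(C/C(C)=C/C(=O)OC)[C@H]([Hg]Br)[C@H]1C
F3 | step 15 | tert-butyl{2-[(3S,4R,6R)-4,6-dimethyl-6-[(2E,4E)-2-methyl-5-(4,4,5,5-tetramethyl-1,3,2-dioxaborolan-2-yl)penta-2,4-dien-1-yl]-1,2-dioxan-3-yl]ethoxy}dimethylsilane | CC(C)(C)[Si](C)(C)OCC[C@@H]1OO[C@@](C)(C/C(C)=C/C=C/B2OC(C)(C)C(C)(C)O2)C[C@H]1C
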